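## The problem

Target 18 is an achiral bibenzyl: two benzene rings joined by a saturated Cα–Cβ bridge and carrying three 4-hydroxybenzyl groups, one methyl ether and two further phenols. Ring A is a pentasubstituted, phloroglucinol-derived ring: C1 bears the methoxy group, C3 a free hydroxyl, C4 and C6 one 4-hydroxybenzyl group each, and C5, wedged between those two benzyl groups, bears Cα; only C2 is unsubstituted. Ring B carries Cβ at C1′, a 4-hydroxybenzyl group at C2′ and a hydroxyl at C5′. There is no stereocenter, so nothing has to be controlled or relayed; the only stereocenter the plan creates is a transient boron-bearing Cβ that is removed again. The tasks are regiochemical and steric: the three oxygens of ring A must be told apart, the benzyl groups must go to C4 and C6 and not to C2, and a carbon chain must be attached at the most crowded position of the molecule. The material is fragile in predictable ways: five electron-rich phenols (air oxidation, stray electrophilic substitution), three doubly benzylic methylene groups that are acidic towards organolithiums and oxidisable, and a methyl ether that must outlive the removal of every other oxygen protecting group. The enabling feature is twofold: C5 of ring A sits where the third oxygen of a phloroglucinol would be, so it can be carried as a phenol and turned into a triflate, and the bridge is a two-carbon unit with exactly one aryl group on each carbon, which is what a vinyl group becomes when it accepts an aryl nucleophile at one end and an aryl electrophile at the other.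

## Retrosynthesis

**18 back to 16.** The five phenols are masked as benzyl ethers, so 18 comes from penta-O-benzyl ether 17 by cleavage of five O–CH2Ph bonds in one hydrogenolysis that leaves the methyl ether alone. Benzyl is preferred to silyl or acetal groups because it tolerates sodium phenoxide chemistry, tert-butyllithium at low temperature, palladium catalysis and fluoride. Compound 17 is in turn the C–H form of benzylic boronate 16; the C–B bond at Cβ is accepted as a disposable by-product of the coupling, and the forward step only has to replace boron by hydrogen without touching five ethers.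

**16 back to 7, 13 and 14.** Both bridge-to-ring bonds, C5–Cα and Cβ–C1′, are cut at once, leaving ring A as triflate 7, the bridge as vinylboronic ester 13 and ring B as aryllithium 14. Cutting Cα–Cβ instead would need a one-carbon substituent at C5, and there is no regiochemical handle for placing a formyl or halomethyl group between two benzyl groups on a ring whose open positions are all activated; an oxygen at C5 comes free with the phloroglucinol core. Cutting only C5–Cα or only Cβ–C1′ would require a separately made styrene or arylethyl metal. The double cut reduces the bridge to a commercial reagent and gives two fragments of similar size. The forward reaction is a conjunctive cross-coupling under Pd(OAc)2 and the MandyPhos-type ligand (Sp,Sp)-1,1′-bis[bis(4-methoxy-3,5-dimethylphenyl)phosphino]-2,2′-bis[(R)-α-(dimethylamino)benzyl]ferrocene. It must achieve oxidative addition into a doubly ortho-substituted triflate and alkene binding at a crowded palladium centre, and it must outrun direct aryl transfer.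

**14 back to 8 and 10.** Aryllithium 14 is the bromine–lithium exchange product of bromide 12. The diarylmethane of 12 is cut between the benzylic carbon and the 4-(benzyloxy)phenyl ring, giving carbinol 11 and then aldehyde 9 plus Grignard reagent 10; 9 is the benzyl ether of commercial 8. A Friedel–Crafts benzylation of a 3-bromophenol ether would give ortho/para mixtures, whereas 8 already holds bromine, oxygen and the benzylic carbon in the required 1,2,4-relationship. The forward steps are routine.

**7 back to 1 and 3.** Triflate 7 comes from phenol 6 by O-sulfonylation. In 6 the two C–CH2Ar bonds at C4 and C6 are cut, leading to phenol 2 and two molecules of benzylic chloride 3. The single free hydroxyl of 2 is the oxygen that will become the triflate, so the same atom directs both benzylations to its ortho carbons and then serves as the coupling handle. The forward reaction must favour ortho C-alkylation of the phenoxide over O-alkylation and over attack at the para carbon (C2 of ring A); it passes through mono-benzylated phenols 4 and 5, which converge on 6. Phenol 2 is the mono-benzyl ether of symmetrical 1, a statistical but simple desymmetrisation that also fixes which oxygen ends as the free C3 hydroxyl.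

## Roads not taken

Alternative 1: Ring A by Michael–Claisen annulation, aromatised late. The cut goes through ring A itself (C4–C5 and C1–C2). The more substituted enolate of 4-[4-(benzyloxy)phenyl]butan-2-one A2 would add to the β-carbon of an α-benzyl enoate that already carries ring B and the bridge, methyl (E)-2-[4-(benzyloxy)benzyl]-5-{5-(benzyloxy)-2-[4-(benzyloxy)benzyl]phenyl}pent-2-enoate A3. The methyl carbon of the ketone would then close onto the ester to give the all-trans meso cyclohexane-1,3-dione A1.
- Merits: every substituent of ring A is placed by bond construction, so no benzyl regiochemistry arises, and no crowded aryl–alkyl coupling is needed because the bridge is present before the ring exists. Dione A1 is symmetric, so O-methylation of either carbonyl followed by dehydrogenation would give the methoxy/hydroxy pattern without a statistical step.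
- Weak points: a secondary ketone enolate must add to a trisubstituted, β-alkyl-α-benzyl acrylate, which is a poor acceptor and can be deprotonated at its γ-carbon. Ketone A2 must enolise first at C3 and then at the methyl group. The final dehydrogenation of a fully substituted dione must be done next to five benzyl ethers and three electron-rich benzylic methylenes that the usual quinone or halogen oxidants also attack. Enoate A3 itself needs several further steps from bromide 12.
- Comparison: this road is better than the chosen plan on ring A regiochemistry and avoids the hindered coupling. The chosen plan offers a shorter, convergent sequence from aromatic building blocks and no late oxidation of a sensitive intermediate.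

Alternative 2: Aryne acyl-alkylation for the C4/C5 pair. The cut is C5–Cα and C4–C(=O). The aryne released by fluoride from 3,5-dimethoxy-2-(trimethylsilyl)phenyl trifluoromethanesulfonate A5 would insert into the CH2–C(=O) bond of methyl 3-[4-(benzyloxy)phenyl]-3-oxopropanoate A6, giving methyl 2-{2-[4-(benzyloxy)benzoyl]-3,5-dimethoxyphenyl}acetate A4.
- Merits: the insertion of a β-ketoester such as A6 is a known reaction type for alkoxy-substituted arynes, and the methoxy group of the aryne from A5 steers the enolate to the distal aryne carbon. The ketone in A4 lies ortho to one methoxy group, so a chelating Lewis acid could free exactly the C3 oxygen, which differentiates the ring A oxygens more cleanly than the statistical step 1.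
- Weak points: A4 holds only a fraction of the target. The C6 benzyl group must still be placed by electrophilic substitution in competition with C2. The acetate arm must be extended to Cβ and joined to ring B, most simply by adding aryllithium 14 to a derived carbonyl and deoxygenating. Two benzylic carbonyl groups must be reduced. The post-key-step sequence is long and linear.
- Comparison: its key step is sterically easier and better precedented for its substrate class than step 7. The chosen plan forms the hardest bond and unites the whole skeleton in one operation.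

Alternative 3: Ring B by cycloaddition. The cut goes through ring B (C6′–C1′ and C3′–C2′). (E)-1-Methoxy-3-(trimethylsilyloxy)buta-1,3-diene A9 would add across the triple bond of 5-{3-(benzyloxy)-2,6-bis[4-(benzyloxy)benzyl]-5-methoxyphenyl}-1-[4-(benzyloxy)phenyl]pent-2-yn-1-one A8. Acid-induced loss of the methoxy and silyl groups would then give the tetra-O-benzyl 2′-aroyl phenol A7.
- Merits: the polarity of diene A9 fixes the C5′ hydroxyl and the C2′ aroyl group without ambiguity, no aryllithium bearing an acidic diarylmethane is needed, and a ketone para to a free phenol, as in A7, is easily reduced to the methylene.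
- Weak points: ynone A8 already contains complete ring A with its C5–Cα bond, so the problem of attaching carbon between the two benzyl groups is moved, not solved, and would still need a coupling on triflate 7. The ynone is a sensitive acceptor that must carry ring A through several steps, and the ketone reduction and an extra protecting-group decision follow.
- Comparison: the cycloaddition is sterically less demanding than step 7 and is the safer single step. The chosen plan is shorter, prepares ring B separately in three routine steps, and spends the hindered coupling on the step that also completes the skeleton.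

Key step: step 7

Assumption: boronate 16 is carried forward as whatever mixture of enantiomers the single-enantiomer ligand delivers, since its only stereocenter is removed in step 8; it is therefore drawn without configuration.

## Steps

Step 1
Reactants: 1 5-methoxyresorcinol (5-methoxybenzene-1,3-diol)
Product: 2 3-(benzyloxy)-5-methoxyphenol
Conditions: BnBr (1.0 equiv), K2CO3, acetone, reflux
Reagents that add atoms: benzyl bromide, BrCc1ccccc1
Why: Williamson ether synthesis on one of two equivalent phenols; with one equivalent of benzyl bromide the mono-ether should be the main component of a statistical mixture, and the polar diol (recycled) and the non-polar bis-ether are readily separated from it.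

Step 2
Reactants: 2 3-(benzyloxy)-5-methoxyphenol; 3 4-(benzyloxy)benzyl chloride (2.1 equiv)
Product: 6 3-(benzyloxy)-2,6-bis[4-(benzyloxy)benzyl]-5-methoxyphenol, via mono-C-benzyl phenol 4 (not isolated), via regioisomeric mono-C-benzyl phenol 5 (not isolated)
Conditions: NaH (2.2 equiv), toluene, 0 °C to rt; then 3, 110 °C
Reagents that add atoms: none
Why: Ortho C-alkylation of a sodium phenoxide in a non-polar solvent: in toluene the aggregated, tightly ion-paired phenoxide shields oxygen and delivers the benzylic electrophile to the flanking carbons through a sodium-bridged cyclic transition state, and the phloroglucinol-type ring is strongly carbon-nucleophilic. The mono-benzyl phenols 4 and 5 are deprotonated again by the second equivalent of NaH and both converge on 6, the carbon para to the phenoxide oxygen being left unsubstituted.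

Step 3
Reactants: 6 3-(benzyloxy)-2,6-bis[4-(benzyloxy)benzyl]-5-methoxyphenol
Product: 7 3-(benzyloxy)-2,6-bis[4-(benzyloxy)benzyl]-5-methoxyphenyl trifluoromethanesulfonate
Conditions: Tf2O, pyridine, CH2Cl2, 0 °C to rt
Reagents that add atoms: trifluoromethanesulfonic anhydride, O=S(=O)(OS(=O)(=O)C(F)(F)F)C(F)(F)F
Why: O-Sulfonylation of a phenol; the small, highly electrophilic anhydride reaches an oxygen flanked by two benzylic methylene groups, as in the routine triflation of 2,6-dialkylphenols, and the ether groups are inert.

Step 4
Reactants: 8 2-bromo-4-hydroxybenzaldehyde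
Product: 9 4-(benzyloxy)-2-bromobenzaldehyde
Conditions: BnBr, K2CO3, DMF, rt
Reagents that add atoms: benzyl bromide, BrCc1ccccc1
Why: Williamson ether synthesis on an acidic para-formyl phenol; the aldehyde and the aryl bromide are untouched.

Step 5
Reactants: 9 4-(benzyloxy)-2-bromobenzaldehyde; 10 [4-(benzyloxy)phenyl]magnesium bromide (commercial THF solution)
Product: 11 (RS)-[4-(benzyloxy)-2-bromophenyl][4-(benzyloxy)phenyl]methanol
Conditions: 4-BnOC6H4MgBr (1.0 M in THF), THF, 0 °C; then aq. NH4Cl
Reagents that add atoms: none
Why: Grignard addition to an aromatic aldehyde; an aryl Grignard reagent does not exchange with the aryl bromide at 0 °C, and the carbinol center is formed racemic and removed in step 6.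

Step 6
Reactants: 11 (RS)-[4-(benzyloxy)-2-bromophenyl][4-(benzyloxy)phenyl]methanol
Product: 12 4-(benzyloxy)-1-[4-(benzyloxy)benzyl]-2-bromobenzene
Conditions: Et3SiH, CF3CO2H, CH2Cl2, 0 °C
Reagents that add atoms: none
Why: Ionic hydrogenation of a benzhydrol: the diarylmethyl cation, stabilised by two para-alkoxy groups, forms readily in cold acid and is captured by the silane hydride; aryl benzyl ethers and the aryl bromide tolerate brief exposure to cold trifluoroacetic acid.

Step 7
Reactants: 12 4-(benzyloxy)-1-[4-(benzyloxy)benzyl]-2-bromobenzene; 13 4,4,5,5-tetramethyl-2-vinyl-1,3,2-dioxaborolane; 7 3-(benzyloxy)-2,6-bis[4-(benzyloxy)benzyl]-5-methoxyphenyl trifluoromethanesulfonate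
Product: 16 2-[1-{5-(benzyloxy)-2-[4-(benzyloxy)benzyl]phenyl}-2-{3-(benzyloxy)-2,6-bis[4-(benzyloxy)benzyl]-5-methoxyphenyl}ethyl]-4,4,5,5-tetramethyl-1,3,2-dioxaborolane (mixture of enantiomers at the boron-bearing carbon), via aryllithium 14 (not isolated), via lithium vinylborate complex 15 (not isolated)
Conditions: 12, t-BuLi (2.0 equiv), THF, −78 °C; 13, −78 °C to rt; then NaOTf, Pd(OAc)2 (cat.), (Sp,Sp)-1,1′-bis[bis(4-methoxy-3,5-dimethylphenyl)phosphino]-2,2′-bis[(R)-α-(dimethylamino)benzyl]ferrocene (cat.), 7, THF, 60 °C
Reagents that add atoms: none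
Why: Bromine–lithium exchange at −78 °C gives aryllithium 14, which is trapped at once by 13 as the four-coordinate borate 15 before it can abstract a proton from a diarylmethane methylene. Pd(OAc)2 is reduced in the flask to zerovalent palladium carrying the bisphosphine, which adds oxidatively to the C5–O bond of triflate 7 to give a cationic arylpalladium species of divalent palladium. This binds the vinyl group of 15, and the π-activation triggers a 1,2-shift of the ring B aryl group from boron to the boron-bearing carbon, anti to palladium, while palladium bonds to the terminal carbon (Cβ–C1′ formed). Reductive elimination from the aryl(alkyl)palladium intermediate then forms C5–Cα and returns zerovalent palladium. The closest known reaction type is the palladium-catalysed three-component conjunctive cross-coupling of aryllithium-derived vinylboron ate complexes with aryl triflates; no ring is closed. The new stereocenter at Cβ is set by the face of the alkene that the chiral ligand lets palladium bind, and its sense is immaterial because step 8 removes it. The step needs the conjunctive pathway to win over direct Suzuki-type aryl transfer and over β-hydride elimination. The non-coordinating triflate, the chelating bisphosphine that leaves no open site for a boron-to-palladium oxygen bridge, and NaOTf, which removes bromide as NaBr, secure this, and the two ortho benzyl groups of ring A slow biaryl formation more than they slow alkene binding.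

Step 8
Reactants: 16 2-[1-{5-(benzyloxy)-2-[4-(benzyloxy)benzyl]phenyl}-2-{3-(benzyloxy)-2,6-bis[4-(benzyloxy)benzyl]-5-methoxyphenyl}ethyl]-4,4,5,5-tetramethyl-1,3,2-dioxaborolane
Product: 17 1-(benzyloxy)-3-(2-{5-(benzyloxy)-2-[4-(benzyloxy)benzyl]phenyl}ethyl)-2,4-bis[4-(benzyloxy)benzyl]-5-methoxybenzene
Conditions: Bu4NF·3H2O, toluene, 60 °C
Reagents that add atoms: none
Why: Fluoride-promoted protodeboronation of a benzylic boronic ester: fluoride adds to boron, the C–B bond of the borate ionises towards a benzylic carbanion, and the water of hydration protonates it; ethers and diarylmethanes are inert and the transient stereocenter disappears.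

Step 9
Reactants: 17 1-(benzyloxy)-3-(2-{5-(benzyloxy)-2-[4-(benzyloxy)benzyl]phenyl}ethyl)-2,4-bis[4-(benzyloxy)benzyl]-5-methoxybenzene
Product: 18 3-(2-{5-hydroxy-2-[(4-hydroxyphenyl)methyl]phenyl}ethyl)-2,4-bis[(4-hydroxyphenyl)methyl]-5-methoxyphenol (CNP0147493.0)
Conditions: H2 (1 atm), 10% Pd/C, EtOAc–MeOH, rt
Reagents that add atoms: none
Why: Catalytic hydrogenolysis of five aryl benzyl ethers; the aryl methyl ether and the diarylmethane and bibenzyl C–C bonds are stable under these conditions.

## Compound list

1 | 5-methoxyresorcinol | COc1cc(O)cc(O)c1 | starting material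
2 | 3-(benzyloxy)-5-methoxyphenol | COc1cc(O)cc(OCc2ccccc2)c1 | intermediate
3 | 4-(benzyloxy)benzyl chloride | ClCc1ccc(OCc2ccccc2)cc1 | starting material
4 | 3-(benzyloxy)-2-[4-(benzyloxy)benzyl]-5-methoxyphenol | COc1cc(O)c(Cc2ccc(OCc3ccccc3)cc2)c(OCc2ccccc2)c1 | intermediate (not isolated)
5 | 5-(benzyloxy)-2-[4-(benzyloxy)benzyl]-3-methoxyphenol | COc1cc(OCc2ccccc2)cc(O)c1Cc1ccc(OCc2ccccc2)cc1 | intermediate (not isolated)
6 | 3-(benzyloxy)-2,6-bis[4-(benzyloxy)benzyl]-5-methoxyphenol | COc1cc(OCc2ccccc2)c(Cc2ccc(OCc3ccccc3)cc2)c(O)c1Cc1ccc(OCc2ccccc2)cc1 | intermediate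
7 | 3-(benzyloxy)-2,6-bis[4-(benzyloxy)benzyl]-5-methoxyphenyl trifluoromethanesulfonate | COc1cc(OCc2ccccc2)c(Cc2ccc(OCc3ccccc3)cc2)c(OS(=O)(=O)C(F)(F)F)c1Cc1ccc(OCc2ccccc2)cc1 | intermediate
8 | 2-bromo-4-hydroxybenzaldehyde | O=Cc1ccc(O)cc1Br | starting material
9 | 4-(benzyloxy)-2-bromobenzaldehyde | O=Cc1ccc(OCc2ccccc2)cc1Br | intermediate
10 | [4-(benzyloxy)phenyl]magnesium bromide | Br[Mg]c1ccc(OCc2ccccc2)cc1 | starting material
11 | (RS)-[4-(benzyloxy)-2-bromophenyl][4-(benzyloxy)phenyl]methanol | OC(c1ccc(OCc2ccccc2)cc1)c1ccc(OCc2ccccc2)cc1Br | intermediate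
12 | 4-(benzyloxy)-1-[4-(benzyloxy)benzyl]-2-bromobenzene | Brc1cc(OCc2ccccc2)ccc1Cc1ccc(OCc2ccccc2)cc1 | intermediate
13 | 4,4,5,5-tetramethyl-2-vinyl-1,3,2-dioxaborolane | C=CB1OC(C)(C)C(C)(C)O1 | starting material
14 | {5-(benzyloxy)-2-[4-(benzyloxy)benzyl]phenyl}lithium | [Li]c1cc(OCc2ccccc2)ccc1Cc1ccc(OCc2ccccc2)cc1 | intermediate (not isolated)
15 | lithium {5-(benzyloxy)-2-[4-(benzyloxy)benzyl]phenyl}(ethenyl)(pinacolato)borate | [Li+].C=C[B-]1(OC(C)(C)C(C)(C)O1)c1cc(OCc2ccccc2)ccc1Cc1ccc(OCc2ccccc2)cc1 | intermediate (not isolated)
16 | 2-[1-{5-(benzyloxy)-2-[4-(benzyloxy)benzyl]phenyl}-2-{3-(benzyloxy)-2,6-bis[4-(benzyloxy)benzyl]-5-methoxyphenyl}ethyl]-4,4,5,5-tetramethyl-1,3,2-dioxaborolane (mixture of enantiomers, configuration not needed) | COc1cc(OCc2ccccc2)c(Cc2ccc(OCc3ccccc3)cc2)c(CC(B2OC(C)(C)C(C)(C)O2)c2cc(OCc3ccccc3)ccc2Cc2ccc(OCc3ccccc3)cc2)c1Cc1ccc(OCc2ccccc2)cc1 | intermediate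
17 | 1-(benzyloxy)-3-(2-{5-(benzyloxy)-2-[4-(benzyloxy)benzyl]phenyl}ethyl)-2,4-bis[4-(benzyloxy)benzyl]-5-methoxybenzene | COc1cc(OCc2ccccc2)c(Cc2ccc(OCc3ccccc3)cc2)c(CCc2cc(OCc3ccccc3)ccc2Cc2ccc(OCc3ccccc3)cc2)c1Cc1ccc(OCc2ccccc2)cc1 | intermediate
18 | 3-(2-{5-hydroxy-2-[(4-hydroxyphenyl)methyl]phenyl}ethyl)-2,4-bis[(4-hydroxyphenyl)methyl]-5-methoxyphenol (achiral) | COc1cc(O)c(Cc2ccc(O)cc2)c(CCc2cc(O)ccc2Cc2ccc(O)cc2)c1Cc1ccc(O)cc1 | target

## Step count and risk

Total step count: 9. Longest linear sequence: 6 steps (1 → 2 → 6 → 7 → 16 → 17 → 18; the ring B branch 8 → 9 → 11 → 12 → 16 → 17 → 18 is equally long).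

**Step 7 (key step).** Three processes may defeat it. Direct transfer of the ring B aryl group to palladium (Suzuki-type coupling) may compete. Alkene binding at a palladium centre crowded by two ortho benzyl groups and a bulky bisphosphine may be so slow that the triflate is merely reduced or hydrolysed. Proton transfer from a diarylmethane methylene to the aryllithium may occur before boron capture. Fallback: form only the C5–Cα bond by an alkylborane coupling, leaving Cβ–C1′ to a prior vinylation. Bromide 12 and vinylboronate 13 would be joined by Suzuki–Miyaura coupling (PdCl2(dppf), K2CO3, dioxane–water) to give 4-(benzyloxy)-1-[4-(benzyloxy)benzyl]-2-ethenylbenzene F5. Hydroboration with 9-borabicyclo[3.3.1]nonane would give 9-(2-{5-(benzyloxy)-2-[4-(benzyloxy)benzyl]phenyl}ethyl)-9-borabicyclo[3.3.1]nonane F6. B-alkyl Suzuki–Miyaura coupling of F6 with triflate 7 (Pd(OAc)2, 2-dicyclohexylphosphino-2′,6′-dimethoxybiphenyl, K3PO4, THF–water), a ligand class that tolerates doubly ortho-substituted electrophiles, would give 17 directly. The fallback sets out from 12 and 7 and returns at 17, making step 8 unnecessary.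

**Step 2.** Alkylation at oxygen or at the carbon para to the phenoxide oxygen, or a second alkylation at an already benzylated carbon with loss of aromaticity, may erode the ortho,ortho-selectivity, because all three ring carbons are activated. Fallback: boron-templated ortho-hydroxyalkylation followed by ionic reduction, which can only reach ortho positions. Phenol 2, 4-(benzyloxy)benzaldehyde and phenylboronic acid (catalytic propionic acid, toluene, reflux with removal of water) would give 7-(benzyloxy)-4-[4-(benzyloxy)phenyl]-5-methoxy-2-phenyl-4H-1,3,2-benzodioxaborin F1 and its regioisomer 5-(benzyloxy)-4-[4-(benzyloxy)phenyl]-7-methoxy-2-phenyl-4H-1,3,2-benzodioxaborin F2. Et3SiH/CF3CO2H would cleave the benzylic C–O bond of each, giving 5 and 4 respectively. A second round of the same two operations would convert 5 into 5-(benzyloxy)-8-[4-(benzyloxy)benzyl]-4-[4-(benzyloxy)phenyl]-7-methoxy-2-phenyl-4H-1,3,2-benzodioxaborin F3 and 4 into 7-(benzyloxy)-8-[4-(benzyloxy)benzyl]-4-[4-(benzyloxy)phenyl]-5-methoxy-2-phenyl-4H-1,3,2-benzodioxaborin F4, both of which would be reduced to 6. The fallback sets out from 2 and returns at 6.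

**Step 8.** Ionisation of the C–B bond of a secondary benzylic boronate buried between two substituted rings may be slow, so that air oxidation to the alcohol or simple recovery of 16 competes. Fallback: replace boron by oxygen and remove the oxygen through an alkene. Oxidation of 16 (H2O2, NaOH, THF–water, 0 °C) would give 1-{5-(benzyloxy)-2-[4-(benzyloxy)benzyl]phenyl}-2-{3-(benzyloxy)-2,6-bis[4-(benzyloxy)benzyl]-5-methoxyphenyl}ethanol F7. Dehydration with the Burgess reagent (toluene, 60 °C) would give the stilbene 1-(benzyloxy)-3-[(E)-2-{5-(benzyloxy)-2-[4-(benzyloxy)benzyl]phenyl}ethenyl]-2,4-bis[4-(benzyloxy)benzyl]-5-methoxybenzene F8. Under the conditions of step 9 the double bond would be saturated and the five benzyl ethers cleaved together. The fallback sets out from 16 and returns at 18.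

**Step 9.** Hydrogenolysis may stall before all five ethers are cleaved, because the ring A ether is crowded and traces of phosphine, boron or fluoride from steps 7 and 8 can poison the catalyst, leaving partially benzylated material. Fallback: Lewis-acid debenzylation of 17 with BCl3 and pentamethylbenzene as cation scavenger (CH2Cl2, −78 °C), which spares the aryl methyl ether at that temperature. It sets out from 17 and returns at 18 and makes no new compound; its entry is F0.

## Further compounds

F1 | step 2 | 7-(benzyloxy)-4-[4-(benzyloxy)phenyl]-5-methoxy-2-phenyl-4H-1,3,2-benzodioxaborin (racemic) | COc1cc(OCc2ccccc2)cc2OB(c3ccccc3)OC(c3ccc(OCc4ccccc4)cc3)c12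
F2 | step 2 | 5-(benzyloxy)-4-[4-(benzyloxy)phenyl]-7-methoxy-2-phenyl-4H-1,3,2-benzodioxaborin (racemic) | COc1cc2OB(c3ccccc3)OC(c3ccc(OCc4ccccc4)cc3)c2c(OCc2ccccc2)c1
F3 | step 2 | 5-(benzyloxy)-8-[4-(benzyloxy)benzyl]-4-[4-(benzyloxy)phenyl]-7-methoxy-2-phenyl-4H-1,3,2-benzodioxaborin (racemic) | COc1cc(OCc2ccccc2)c2c(OB(c3ccccc3)OC2c2ccc(OCc3ccccc3)cc2)c1Cc1ccc(OCc2ccccc2)cc1
F4 | step 2 | 7-(benzyloxy)-8-[4-(benzyloxy)benzyl]-4-[4-(benzyloxy)phenyl]-5-methoxy-2-phenyl-4H-1,3,2-benzodioxaborin (racemic) | COc1cc(OCc2ccccc2)c(Cc2ccc(OCc3ccccc3)cc2)c2OB(c3ccccc3)OC(c3ccc(OCc4ccccc4)cc3)c12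
F5 | step 7 | 4-(benzyloxy)-1-[4-(benzyloxy)benzyl]-2-ethenylbenzene | C=Cc1cc(OCc2ccccc2)ccc1Cc1ccc(OCc2ccccc2)cc1
F6 | step 7 | 9-(2-{5-(benzyloxy)-2-[4-(benzyloxy)benzyl]phenyl}ethyl)-9-borabicyclo[3.3.1]nonane | C(Cc1cc(OCc2ccccc2)ccc1Cc1ccc(OCc2ccccc2)cc1)B1C2CCCC1CCC2
F7 | step 8 | 1-{5-(benzyloxy)-2-[4-(benzyloxy)benzyl]phenyl}-2-{3-(benzyloxy)-2,6-bis[4-(benzyloxy)benzyl]-5-methoxyphenyl}ethanol (mixture of enantiomers) | COc1cc(OCc2ccccc2)c(Cc2ccc(OCc3ccccc3)cc2)c(CC(O)c2cc(OCc3ccccc3)ccc2Cc2ccc(OCc3ccccc3)cc2)c1Cc1ccc(OCc2ccccc2)cc1
F8 | step 8 | 1-(benzyloxy)-3-[(E)-2-{5-(benzyloxy)-2-[4-(benzyloxy)benzyl]phenyl}ethenyl]-2,4-bis[4-(benzyloxy)benzyl]-5-methoxybenzene | COc1cc(OCc2ccccc2)c(Cc2ccc(OCc3ccccc3)cc2)c(/C=C/c2cc(OCc3ccccc3)ccc2Cc2ccc(OCc3ccccc3)cc2)c1Cc1ccc(OCc2ccccc2)cc1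
F0 | step 9 | none | none
A1 | alternative 1 | all-trans 4,6-bis[4-(benzyloxy)benzyl]-5-(2-{5-(benzyloxy)-2-[4-(benzyloxy)benzyl]phenyl}ethyl)cyclohexane-1,3-dione (meso) | O=C1CC(=O)[C@@H](Cc2ccc(OCc3ccccc3)cc2)[C@H](CCc2cc(OCc3ccccc3)ccc2Cc2ccc(OCc3ccccc3)cc2)[C@H]1Cc1ccc(OCc2ccccc2)cc1
A2 | alternative 1 | 4-[4-(benzyloxy)phenyl]butan-2-one | CC(=O)CCc1ccc(OCc2ccccc2)cc1
A3 | alternative 1 | methyl (E)-2-[4-(benzyloxy)benzyl]-5-{5-(benzyloxy)-2-[4-(benzyloxy)benzyl]phenyl}pent-2-enoate | COC(=O)/C(Cc1ccc(OCc2ccccc2)cc1)=C/CCc1cc(OCc2ccccc2)ccc1Cc1ccc(OCc2ccccc2)cc1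
A4 | alternative 2 | methyl 2-{2-[4-(benzyloxy)benzoyl]-3,5-dimethoxyphenyl}acetate | COC(=O)Cc1cc(OC)cc(OC)c1C(=O)c1ccc(OCc2ccccc2)cc1
A5 | alternative 2 | 3,5-dimethoxy-2-(trimethylsilyl)phenyl trifluoromethanesulfonate | COc1cc(OC)c([Si](C)(C)C)c(OS(=O)(=O)C(F)(F)F)c1
A6 | alternative 2 | methyl 3-[4-(benzyloxy)phenyl]-3-oxopropanoate | COC(=O)CC(=O)c1ccc(OCc2ccccc2)cc1
A7 | alternative 3 | {2-[2-{3-(benzyloxy)-2,6-bis[4-(benzyloxy)benzyl]-5-methoxyphenyl}ethyl]-4-hydroxyphenyl}[4-(benzyloxy)phenyl]methanone | COc1cc(OCc2ccccc2)c(Cc2ccc(OCc3ccccc3)cc2)c(CCc2cc(O)ccc2C(=O)c2ccc(OCc3ccccc3)cc2)c1Cc1ccc(OCc2ccccc2)cc1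
A8 | alternative 3 | 5-{3-(benzyloxy)-2,6-bis[4-(benzyloxy)benzyl]-5-methoxyphenyl}-1-[4-(benzyloxy)phenyl]pent-2-yn-1-one | COc1cc(OCc2ccccc2)c(Cc2ccc(OCc3ccccc3)cc2)c(CCC#CC(=O)c2ccc(OCc3ccccc3)cc2)c1Cc1ccc(OCc2ccccc2)cc1
A9 | alternative 3 | (E)-1-methoxy-3-(trimethylsilyloxy)buta-1,3-diene | CO/C=C/C(=C)O[Si](C)(C)C
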